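**Plan**
- **Cuts:** the two N–H hydrogens come off first, which turns the target into the quinoid 3,3'-biindolylidene. C2–Br, C2–C3, C3'–C2' and C2'–Br then fall together. The isocyanide carbons go back to formyl groups, and C3a–C3 and C3a'–C3' go back to Sonogashira couplings.
- **Feature used:** the chain Br–C2–C3–C3'–C2'–Br runs through both pyrrole rings. With the two N–H hydrogens removed, it equals an alkyne (C3≡C3') held between two isocyanide carbons (C2, C2') plus one Br2.
- **Forward order:** both 5,6-dibromobenzo rings come ready-made from 3,4-dibromoaniline and are joined through a two-carbon unit. The two five-membered rings then close one after the other in one radical chain, and reduction makes them aromatic.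
- **Stereochemistry:** the target has no stereocentre. The only stereo-element on the way, the C3=C3' double bond of the biindolylidene, vanishes in the last step.

Key step: step 5

Remark: the biindolylidene of the key step is drawn as its E isomer, although either geometry leads to the same target, and rotation about C3–C3' in the target is taken not to give separable atropisomers, in line with its stereo-free SMILES.

Step 1
Reactants: 1 3,4-dibromoaniline
Product: 2 4,5-dibromo-2-iodoaniline
Conditions: NIS (1.05 equiv), DMF, 0 °C to rt, dark
Reagents that add atoms: N-iodosuccinimide, O=C1CCC(=O)N1I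
Why: Electrophilic aromatic iodination directed by the amino group, in which the para position is blocked by bromine and one ortho position is wedged between NH2 and Br, so iodine should enter only at the open ortho carbon.

Step 2
Reactants: 2 4,5-dibromo-2-iodoaniline (2 equiv); 3 ethynyltrimethylsilane (1 equiv)
Product: 6 2,2'-(ethyne-1,2-diyl)bis(4,5-dibromoaniline), via 4,5-dibromo-2-[(trimethylsilyl)ethynyl]aniline 4 (not isolated), via 4,5-dibromo-2-ethynylaniline 5 (not isolated)
Conditions: PdCl2(PPh3)2 (5 mol %), CuI (10 mol %), DBU (6 equiv), H2O (1 equiv per 3), MeCN, rt, Ar
Reagents that add atoms: ethynyltrimethylsilane 3, C#C[Si](C)(C)C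
Why: One-pot double Sonogashira coupling in which DBU and water cleave the C–Si bond of 4 after the first coupling, and at room temperature zerovalent palladium inserts into C–I far faster than into C–Br, so the four bromines should stay in place.

Step 3
Reactants: 6 2,2'-(ethyne-1,2-diyl)bis(4,5-dibromoaniline)
Product: 7 N,N'-[ethyne-1,2-diylbis(4,5-dibromobenzene-2,1-diyl)]diformamide
Conditions: HCO2Ac (4 equiv, premade from Ac2O and HCO2H, 55 °C), THF, 0 °C to rt
Reagents that add atoms: acetic formic anhydride, CC(=O)OC=O
Why: N-Formylation of an aniline with a mixed anhydride, which transfers its more electrophilic formyl group and works at or below room temperature, so the 2-alkynylaniline units get no chance to cyclise to indoles.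

Step 4
Reactants: 7 N,N'-[ethyne-1,2-diylbis(4,5-dibromobenzene-2,1-diyl)]diformamide
Product: 8 1,2-bis(4,5-dibromo-2-isocyanophenyl)ethyne
Conditions: POCl3 (3 equiv), Et3N (12 equiv), THF, 0 °C; cold aq Na2CO3
Reagents that add atoms: none
Why: Formamide dehydration with POCl3 and a tertiary amine, the standard access to 2-alkynylaryl isocyanides, run cold and worked up under basic conditions because such isocyanides are sensitive to acid and heat.

Step 5
Reactants: 8 1,2-bis(4,5-dibromo-2-isocyanophenyl)ethyne; 9 bromine
Product: 10 (E)-2,2',5,5',6,6'-hexabromo-3H,3'H-3,3'-biindolylidene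
Conditions: 9 (1.0 equiv, 0.02 M in PhCF3, syringe pump, 4 h), 8 (2 mM), degassed PhCF3, 450 nm LED, 20 °C, Ar; evaporate cold, use crude
Reagents that add atoms: bromine 9, BrBr
Why: Proposed new method: blue light splits Br2, a bromine atom adds reversibly to one isocyanide carbon of 8 (C2–Br) to give an α-bromoimidoyl σ-radical, this radical attacks the nearer alkyne carbon (C2–C3, first five-membered ring, 5-exo-dig), the α-aryl vinyl radical so placed on C3' adds to the terminal carbon of the second isocyanide (C3'–C2', second five-membered ring, formally 5-endo-dig but in essence an α-addition to a carbene-like carbon), and the cyclic imidoyl radical takes bromine from Br2 (C2'–Br) and so releases the next chain carrier. The closest known reaction types are the tin- and thiyl-radical 5-exo cyclisations of 2-alkynylaryl isocyanides to 2,3-disubstituted indoles, the light-driven halogen addition to the same isocyanides, and, for the second closure, its anionic counterpart in the Ito–Saegusa ring closure of ortho-lithiomethylphenyl isocyanides, whereas a relay through two isocyanides carried by bromine alone is without precedent. The selectivity needed is 5-exo over 6-endo in the first closure, since 6-endo attack would end in a 2,4-dibromo-3-arylquinoline as is known for iodine, and the substrate secures it through the aryl group on the far alkyne carbon, which stabilises the vinyl radical of the 5-exo path, and through the isocyanide ortho on that aryl group, which gives this radical an irreversible exit inside the molecule that simple 2-alkynylaryl isocyanides lack. Ionic attack of bromine is held down by high dilution and syringe-pump addition, and it need not be fatal, because the N-aryl carbonimidic dibromide from α-addition of Br2 to one isocyanide, like the vinyl bromide from early bromine capture at C3', is an isomer of 10 that can hand a bromine atom to a chain radical and thereby re-enter the cascade. No stereocentre is formed, and the one stereo-element, the C3=C3' geometry, should be E because each C2 bromine then faces a C4–H and not the other bromine, which is of no consequence since step 6 removes it.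

Step 6
Reactants: 10 (E)-2,2',5,5',6,6'-hexabromo-3H,3'H-3,3'-biindolylidene
Product: 11 2,2',5,5',6,6'-hexabromo-1H,1'H-3,3'-biindole
Conditions: Na2S2O4 (3 equiv), THF–H2O (4:1), 0 °C, 15 min, N2
Reagents that add atoms: none
Why: Two-electron, two-proton dithionite reduction of the quinoid unit N1=C2–C3=C3'–C2'=N1', the reaction type used for vat dyes and quinone imines, driven by the gain of two aromatic indole rings and expected to be fast enough at 0 °C that the imidoyl bromides escape hydrolysis and no C–Br bond is reduced.

**Compound list**
1 | 3,4-dibromoaniline | Nc1ccc(Br)c(Br)c1 | starting material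
2 | 4,5-dibromo-2-iodoaniline | Nc1cc(Br)c(Br)cc1I | intermediate
3 | ethynyltrimethylsilane | C#C[Si](C)(C)C | starting material
4 | 4,5-dibromo-2-[(trimethylsilyl)ethynyl]aniline | Nc1cc(Br)c(Br)cc1C#C[Si](C)(C)C | intermediate
5 | 4,5-dibromo-2-ethynylaniline | Nc1cc(Br)c(Br)cc1C#C | intermediate
6 | 2,2'-(ethyne-1,2-diyl)bis(4,5-dibromoaniline) | Nc1cc(Br)c(Br)cc1C#Cc1cc(Br)c(Br)cc1N | intermediate
7 | N,N'-[ethyne-1,2-diylbis(4,5-dibromobenzene-2,1-diyl)]diformamide | O=CNc1cc(Br)c(Br)cc1C#Cc1cc(Br)c(Br)cc1NC=O | intermediate
8 | 1,2-bis(4,5-dibromo-2-isocyanophenyl)ethyne | [C-]#[N+]c1cc(Br)c(Br)cc1C#Cc1cc(Br)c(Br)cc1[N+]#[C-] | intermediate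
9 | bromine | BrBr | starting material
10 | (E)-2,2',5,5',6,6'-hexabromo-3H,3'H-3,3'-biindolylidene | BrC1=Nc2cc(Br)c(Br)cc2/C1=C3\C(Br)=Nc4cc(Br)c(Br)cc34 | intermediate
11 | 2,2',5,5',6,6'-hexabromo-1H,1'H-3,3'-biindole | Brc1cc2[nH]c(Br)c(-c3c(Br)[nH]c4cc(Br)c(Br)cc34)c2cc1Br | target

Total step count: 6. Longest linear sequence: 6 (1, 2, 6, 7, 8, 10, 11).

**Steps most likely to fail**

1. **Step 5 (new method).**
 - **Risk:** 6-endo closure of the first imidoyl radical, ionic addition of bromine to isocyanide or alkyne without re-entry into the chain, or bromine capture of the vinyl radical ahead of the second ring closure.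
 - **Fallback:** it uses known chemistry only and reverses the logic, so that the pyrrole rings are made first and the C3–C3' bond and the C2 bromines follow. It sets out from 2 and comes back at 11.
 - **Course:** compound 2 is coupled with an excess of 3 under ordinary Sonogashira conditions (PdCl2(PPh3)2, CuI, Et3N, THF, rt) to 4, now isolated. K2CO3 in MeOH frees 5, and gold-catalysed 5-endo-dig hydroamination (NaAuCl4, EtOH, rt) closes 5,6-dibromo-1H-indole F1. Oxidative C3–C3' homocoupling of the free indole under divalent palladium catalysis (Pd(OCOCF3)2, AgNO3, DMSO, rt) should give 5,5',6,6'-tetrabromo-1H,1'H-3,3'-biindole F2. NBS (2 equiv, THF, 0 °C) should then brominate the only open pyrrole positions, C2 and C2', to give 11.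

2. **Step 6.**
 - **Risk:** hydrolysis of the imidoyl bromide units in the aqueous medium ahead of electron transfer, or reductive loss of the C2 bromines.
 - **Fallback:** the hydrolysis is accepted and the bromines are put back by deoxybromination. It sets out from 10 and comes back at 11.
 - **Course:** stirring 10 in THF–H2O at rt should give (E)-5,5',6,6'-tetrabromoisoindigo F3. Zn in AcOH at rt saturates the central double bond to 5,5',6,6'-tetrabromo-3,3'-biindoline-2,2'-dione F4, a mixture of diastereomers of no consequence. POBr3 in 1,2-dichloroethane at 80 °C converts both lactams into 2-bromoindoles, which is 11.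

3. **Step 4.**
 - **Risk:** incomplete dehydration of the poorly soluble bis-formamide, and acid- or chloride-induced cyclisation or polymerisation of the 2-alkynylaryl isocyanide during reaction and work-up.
 - **Fallback:** it sets out from 6, leaves out 7 and comes back at 8. The isocyanide carbons are supplied by dichlorocarbene instead of a formyl group.
 - **Course:** a Hofmann carbylamine reaction under phase transfer (CHCl3, 50% aq NaOH, BnEt3NCl, CH2Cl2, 40 °C), an all-basic medium that suits the product.

**Further compounds**
F1 | step 5 | 5,6-dibromo-1H-indole | Brc1cc2cc[nH]c2cc1Br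
F2 | step 5 | 5,5',6,6'-tetrabromo-1H,1'H-3,3'-biindole | Brc1cc2[nH]cc(-c3c[nH]c4cc(Br)c(Br)cc34)c2cc1Br
F3 | step 6 | (E)-5,5',6,6'-tetrabromoisoindigo | O=C1Nc2cc(Br)c(Br)cc2/C1=C3\C(=O)Nc4cc(Br)c(Br)cc34
F4 | step 6 | 5,5',6,6'-tetrabromo-3,3'-biindoline-2,2'-dione (mixture of diastereomers) | O=C1Nc2cc(Br)c(Br)cc2C1C1C(=O)Nc2cc(Br)c(Br)cc21
F0 | step 4 | none | none
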